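**Retrosynthetic overview**
- Target ⇒ open the pyranone O1–C2 bond and saturate C2=C3: an (E)-2',6'-dihydroxy-4'-methoxychalcone. The ring C–O bond is the key disconnection; the two phenols are equivalent, so whichever closes, the other becomes the 5-OH.
- Chalcone ⇒ Claisen–Schmidt condensation of 2',6'-dihydroxy-4'-methoxyacetophenone with 2,3,4,5-tetramethoxybenzaldehyde.
- Aldehyde ⇒ formylation of 1,2,3,4-tetramethoxybenzene.
- Ring order: both benzene rings are bought; the pyranone ring is the only ring made, and it is made last.

Assumption: the target has no stereocentre, so there is no enantiomer to select (the only stereo-element en route is the E-alkene of the chalcone); 1 and 4 are taken as catalogue items.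

**Step 1**
Reactants: 1 1,2,3,4-tetramethoxybenzene
Product: 3 2,3,4,5-tetramethoxybenzaldehyde, via α-chloro ether 2 (not isolated)
Conditions: Cl2CHOMe (1.2 equiv), TiCl4 (2.0 equiv), CH2Cl2, −10 → 0 °C, 1 h; then ice/1 M HCl
Reagents that add atoms: dichloromethyl methyl ether, COC(Cl)Cl; water, O
Why: Rieche formylation (Friedel–Crafts-type substitution by the TiCl4-activated dichloromethyl ether, then hydrolysis of 2): the two free positions of 1 are equivalent and ortho/para-activated, so only one mono-aldehyde can form, the formyl group deactivates the ring against a second substitution, and no stereocentre is involved.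

**Step 2**
Reactants: 3 2,3,4,5-tetramethoxybenzaldehyde; 4 1-(2,6-dihydroxy-4-methoxyphenyl)ethan-1-one
Product: 6 (E)-1-(2,6-dihydroxy-4-methoxyphenyl)-3-(2,3,4,5-tetramethoxyphenyl)prop-2-en-1-one, via aldol adduct 5 (not isolated)
Conditions: KOH (50% aq, 12 equiv), EtOH, 0 °C → rt, 48 h, N2; then 2 M HCl, 0 °C, to pH 4
Reagents that add atoms: none
Why: Claisen–Schmidt (crossed aldol) condensation: the aldehyde cannot enolise, the ketone enolate adds to give 5, and E1cB dehydration gives the conjugated enone with the thermodynamically preferred E geometry; aryl methyl ethers and phenoxides are inert to aqueous KOH under N2.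

**Step 3**
Reactants: 6 (E)-1-(2,6-dihydroxy-4-methoxyphenyl)-3-(2,3,4,5-tetramethoxyphenyl)prop-2-en-1-one
Product: 10 5-hydroxy-7-methoxy-2-(2,3,4,5-tetramethoxyphenyl)-4H-chromen-4-one (target), via flavanone 7 (not isolated), via enamine 8 (not isolated), via iminium acetate 9 (not isolated)
Conditions: pyrrolidine (30 mol%), AcOH (60 mol%), H2O (2 equiv), [Ru(bpy)3](PF6)2 (2 mol%), Co(dmgH)2(py)Cl (5 mol%), degassed MeCN, Ar; 60 °C, dark, 2 h; then 450 nm LEDs, 35 °C, 16 h (−H2); aq NaHCO3
Reagents that add atoms: water, O (its oxygen becomes the C-4 carbonyl oxygen when 9 is hydrolysed; the same amount of water is released when 8 forms)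
Why: Proposed new method: a dehydrogenative oxa-Michael annulation by amine/photoredox/cobaloxime triple catalysis, in which pyrrolidinium acetate closes the O1–C2 bond of 6 by 6-endo oxa-Michael addition and condenses the resulting flavanone 7 to enamine 8, photoexcited Ru(bpy)3(2+) (about +0.8 V vs SCE) oxidises only this enamine (about +0.5 V, whereas the tetramethoxyarene and phenols lie above +1.2 V), the radical cation loses the triply activated C2–H (benzylic, α-oxy, allylic to the enamine), and the resulting radical is oxidised by the cobaloxime to the aromatic 4-aminobenzopyrylium ion 9, whose hydrolysis releases 10 and the amine while Co–H plus a proton give H2; aromatisation to the pyrylium makes the reversible C–O closure irreversible without electrophilic halogen or a stoichiometric oxidant near the electron-rich rings, the racemic C2 centre of 7 and 8 is flattened so no stereocentre remains, and the closest known reaction types are the Kabbe amine-catalysed chromanone synthesis and the photoredox/cobaloxime acceptorless desaturation of ketone-derived enamines (β-enaminyl radical chemistry), which to my knowledge have not been merged into an oxidative C–O annulation of a 2'-hydroxychalcone.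

**Compound list**
1 | 1,2,3,4-tetramethoxybenzene | COc1ccc(OC)c(OC)c1OC | starting material
2 | 1-[chloro(methoxy)methyl]-2,3,4,5-tetramethoxybenzene (racemic, Ti-bound in the flask) | COC(Cl)c1cc(OC)c(OC)c(OC)c1OC | intermediate
3 | 2,3,4,5-tetramethoxybenzaldehyde | O=Cc1cc(OC)c(OC)c(OC)c1OC | intermediate
4 | 1-(2,6-dihydroxy-4-methoxyphenyl)ethan-1-one (2',6'-dihydroxy-4'-methoxyacetophenone) | COc1cc(O)c(C(C)=O)c(O)c1 | starting material
5 | 1-(2,6-dihydroxy-4-methoxyphenyl)-3-hydroxy-3-(2,3,4,5-tetramethoxyphenyl)propan-1-one (racemic aldol adduct) | COc1cc(O)c(C(=O)CC(O)c2cc(OC)c(OC)c(OC)c2OC)c(O)c1 | intermediate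
6 | (E)-1-(2,6-dihydroxy-4-methoxyphenyl)-3-(2,3,4,5-tetramethoxyphenyl)prop-2-en-1-one (chalcone) | COc1cc(O)c(C(=O)/C=C/c2cc(OC)c(OC)c(OC)c2OC)c(O)c1 | intermediate
7 | 5-hydroxy-7-methoxy-2-(2,3,4,5-tetramethoxyphenyl)chroman-4-one (racemic flavanone) | COc1cc(O)c2c(c1)OC(c1cc(OC)c(OC)c(OC)c1OC)CC2=O | intermediate
8 | 7-methoxy-4-(pyrrolidin-1-yl)-2-(2,3,4,5-tetramethoxyphenyl)-2H-chromen-5-ol (racemic enamine) | COc1cc(O)c2c(c1)OC(c1cc(OC)c(OC)c(OC)c1OC)C=C2N1CCCC1 | intermediate
9 | 1-[5-hydroxy-7-methoxy-2-(2,3,4,5-tetramethoxyphenyl)-4H-chromen-4-ylidene]pyrrolidin-1-ium acetate (4-pyrrolidinylflavylium salt) | COc1cc(O)c2c(c1)OC(c1cc(OC)c(OC)c(OC)c1OC)=CC2=[N+]1CCCC1.CC(=O)[O-] | intermediate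
10 | 5-hydroxy-7-methoxy-2-(2,3,4,5-tetramethoxyphenyl)-4H-chromen-4-one (achiral) | COc1cc(O)c2c(=O)cc(-c3cc(OC)c(OC)c(OC)c3OC)oc2c1 | target

**Totals**
Total step count: 3. Longest linear sequence: 3 (1 → 3 → 6 → 10; 4 enters at step 2).

**Steps most likely to fail, with fallbacks**

Step 3 (the proposed new step) is the most likely to fail. The hydrogen-bonded 5-hydroxy ketone of 7 may form enamine 8 only slowly, the amine may be held back as the stable salt 9, and chalcone 6 may undergo sensitised photoreactions if ring closure is incomplete before irradiation. The fallback uses known chemistry and sets out from 6: heating 6 with catalytic iodine (10 mol%) in DMSO at 120 °C effects the classical oxidative cyclisation, with DMSO as terminal oxidant. It comes back to the route at 10 and makes no new compound.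

Step 2 is second. The doubly deprotonated, hindered ketone 4 may condense sluggishly with the electron-rich, ortho-substituted aldehyde 3. The fallback changes to a protecting-group strategy and sets out from 4. Treatment with chloromethyl methyl ether and i-Pr2NEt in CH2Cl2 gives 1-[4-methoxy-2,6-bis(methoxymethoxy)phenyl]ethan-1-one F1. This now mono-anionic ketone condenses cleanly with 3 (KOH, EtOH/H2O, rt) to give (E)-1-[4-methoxy-2,6-bis(methoxymethoxy)phenyl]-3-(2,3,4,5-tetramethoxyphenyl)prop-2-en-1-one F2. Both acetals are removed with 3 M HCl in MeOH at 50 °C, and the sequence comes back to the route at 6; any of the material that has already ring-closed to 7 is consumed by step 3 in the same way.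

Step 1 is third. TiCl4 can cleave the methoxy group ortho to the new formyl group if the mixture warms, and the very electron-rich arene can give diarylmethane by-products. The fallback replaces electrophilic substitution by directed ortho-metalation and sets out from 1. n-BuLi/TMEDA in THF at 0 °C gives (2,3,4,5-tetramethoxyphenyl)lithium F3, which is formylated with DMF at −78 °C → rt and quenched with aqueous HCl. It comes back to the route at 3.

**Further compounds**
F1 | step 2 | 1-[4-methoxy-2,6-bis(methoxymethoxy)phenyl]ethan-1-one | COCOc1cc(OC)cc(OCOC)c1C(C)=O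
F2 | step 2 | (E)-1-[4-methoxy-2,6-bis(methoxymethoxy)phenyl]-3-(2,3,4,5-tetramethoxyphenyl)prop-2-en-1-one | COCOc1cc(OC)cc(OCOC)c1C(=O)/C=C/c1cc(OC)c(OC)c(OC)c1OC
F3 | step 1 | (2,3,4,5-tetramethoxyphenyl)lithium | [Li]c1cc(OC)c(OC)c(OC)c1OC
F0 | step 3 | none | none
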